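## Analysis of the target

The target is a monocyclic furan-2(5H)-one (butenolide) in which every ring atom is substituted: O1, the lactone carbonyl C2, C3 with an n-butyl chain, C4 with bromine, and C5 with an exocyclic dibromomethylene group. It has no stereocentres, and because the exocyclic carbon carries two identical bromines the C5=CBr2 bond has no geometry, so the problem is one of constitution only. The O1–C5=CBr2 unit is an enol ester and C4–Br is a vinylogous acyl bromide; the molecule is therefore an acylating and conjugate-accepting electrophile that should not tolerate nucleophiles, aqueous base or low-valent metals for long. The difficulty is the density of functionality: three vinylic bromines of two kinds sit on a five-carbon core that has no ring hydrogen to direct reactivity, and the two C=C bonds are cross-conjugated through the lactone. The strategy rests on C4: since it bears a heteroatom, it can be carried as the C4–OH of a tetronic acid, that is, at the acyl oxidation level. Then C2–C3–C4 is a β-keto ester array, C3–C4 is a Claisen bond between the α-carbon of a hexanoyl group (C2, C3 and the butyl chain) and an ester carbonyl (C4), and O1–C5=CBr2 is simply the enol ester of a dibromopyruvate. The C4 bromine is put in last, so the most labile bond of the target meets no further chemistry.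

## Retrosynthetic reasoning

**C4–Br (12 ⇒ 10, forward through 11).** The first cut is the C4–Br bond. C4 is the β-carbon of the unsaturated lactone, so 12 is the vinylogous acid bromide of the vinylogous acid 10. Cutting here turns the target into a 1,3-dicarbonyl problem and leaves the most electrophilic bond for the end. The forward reaction has to activate the C4 hydroxyl (as 11) and replace it by bromine through addition–elimination, without touching the lactone carbonyl or the C5=CBr2 unit.

**C3–C4 (10 ⇒ 7, forward through 8 and 9).** In 10 the atoms C2, C3 and C4 form a cyclic β-keto ester, and C3–C4 is its Claisen bond. Cutting it opens the ring to 7, in which the future O1 carries both halves: a hexanoyl ester (C2, C3, butyl) and a dibromoacrylate methyl ester (C4, C5, exocyclic carbon). This cut is preferred over the O1–C2 lactone bond, which would require an open-chain precursor with three adjacent carbonyl groups next to a carboxyl group and no stable form, whereas 7 is an ordinary diester. It is also preferred over cuts at C4–C5 or at the exocyclic double bond, because 7 already holds the complete O1–C5=CBr2 unit and no bromine has to be added to the ring side later. The forward reaction must make enolate 8 attack its own methyl ester faster than the enol ester is cleaved; the stability of tetronate 9 drives it.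

**O1–C2 acyl bond (7 ⇒ 4 + 5, forward through 6).** 7 is an enol ester, so the cut is the acyl–oxygen bond, giving acid chloride 5 and enolate 6 of α-keto ester 4. 4 has exactly one acidic C–H, on the carbon that carries both bromines, so enolisation can go only one way and creates the C5=CBr2 double bond and the nucleophilic oxygen together. The forward reaction has to acylate 6 on oxygen and not on carbon; the carbon terminus is a crowded CBr2 centre, which favours oxygen.

**Two C–Br bonds (4 ⇒ 1 + 2, forward through 3).** The last disconnection removes both bromines from the methyl carbon of 4, leaving 1. This is α-halogenation of a ketone with a single enolisable position, so there is no regiochemical question, only one of degree. The forward reaction must stop after the second bromine.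

## Alternatives that were turned down

**Alternative 1:** Annulation of a magnesium carbenoid with a trihaloaldehyde.
- Disconnection: C4–C5 and O1–C2, dividing the ring into methyl 3,3-dibromo-2-butylacrylate A1 (C2, C3, C4, butyl) and tribromoacetaldehyde A3 (C5 and the exocyclic carbon).
- Forward key step: i-PrMgCl would exchange the bromine of A1 that lies cis to the ester, assisted by chelation, to give methyl (E)-3-bromo-2-butyl-3-(chloromagnesio)acrylate A2. A2 adds to A3 and the alkoxide closes onto the cis ester to give racemic 4-bromo-3-butyl-5-(tribromomethyl)furan-2(5H)-one A4. Base-induced loss of HBr across C5 and the CBr3 group would then give 12.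
- For: it is convergent, forms two ring bonds in one flask, and brings the C4 bromine from A1, so no deoxybromination is needed. On these points and on step count it is as strong as or stronger than the chosen route.
- Against: A2 is an α-bromoalkenyl carbenoid and can α-eliminate or rearrange (Fritsch–Buttenberg–Wiechell type). Site selectivity between the geminal bromines rests on chelation alone. A3 offers three more C–Br bonds to halogen–metal exchange, and its alkoxide adducts are prone to haloform-type cleavage.
- Comparison: the chosen route places every bromine by ionic chemistry with no organometallic reagent in a polybrominated environment, and its ring closure has one acidic site and one electrophile.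

**Alternative 2:** Carbonylative lactonisation of a dibromoenone.
- Disconnection: C2–C3 and O1–C2, with C2 supplied by carbon monoxide; the precursor is (E)-3,4-dibromooct-3-en-2-one A5.
- Forward key step: Pd(PPh3)4 (zerovalent palladium) would insert into the C–Br bond at the butyl-bearing carbon, carbon monoxide would insert, and the enol oxygen of the methyl ketone would capture the acylpalladium intermediate. The product is 4-bromo-3-butyl-5-methylenefuran-2(5H)-one A6. Two rounds of bromine addition and dehydrobromination at the exocyclic methylene would then be needed to reach 12.
- For: the ring closure is catalytic and base-mild, and the C4 bromine is carried through. In mildness it is stronger than the chosen Dieckmann closure.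
- Against: A5 has two vinylic C–Br bonds and A6 has a third, more activated one (β to the lactone carbonyl), so the catalyst can consume its own product. The closure also needs the ketone to enolise toward the methyl group. The exocyclic bromines are added afterwards over several operations on an electrophilic bromobutenolide, making the route longer.
- Comparison: the chosen route has the dibromomethylene group complete before the ring is formed and needs no transition metal.

**Alternative 3:** Oxidative ring expansion of a squarate-derived cyclobutenone.
- Disconnection: O1–C2, traced back to a four-membered ring: the furanone derives from racemic 2-butyl-4-(dibromomethyl)-4-hydroxy-3-isopropoxycyclobut-2-en-1-one A7, built from a squaric acid diester.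
- Forward key step: Pb(OAc)4 (tetravalent lead) would oxidise the tertiary alcohol, the bond between the carbonyl and carbinol carbons would break, and the carbinol oxygen would reclose on the acyl carbon. Loss of the CHBr2 proton would then give 3-butyl-5-(dibromomethylene)-4-isopropoxyfuran-2(5H)-one A8. Dealkylation of A8 would give 10, followed by the same final bromination as in the chosen route.
- For: the C3/C4 substitution pattern is fixed by the dependable regiochemistry of squarate additions, and no enolate is generated on an activated ester. On that point it is stronger than the chosen route.
- Against: A7 requires addition of a thermally fragile dibromomethyl carbenoid. The oxidant is a stoichiometric heavy-metal reagent. The outcome at C5 depends on proton loss competing with acetate capture. The sequence is about two steps longer and still ends at 10.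
- Comparison: the chosen route reaches 10 directly in three steps from bulk chemicals.

Key step: step 3

Remark on the chemistry: both substituents on the exocyclic carbon are bromine, so 7, 10 and 12 have no geometric isomers, and the geometry of enolate 8 is without consequence.

## Route

**Step 1**
Reactants: 1 methyl pyruvate; 2 bromine
Product: 4 methyl 3,3-dibromo-2-oxopropanoate, via methyl 3-bromo-2-oxopropanoate 3 (not isolated)
Conditions: Br2 (2.1 equiv, in two portions), conc. H2SO4 (cat.), CHCl3, 25 → 60 °C, HBr swept out with N2; distillation under reduced pressure
Reagents that add atoms: none
Why: Acid-catalysed α-bromination of a ketone through its enol; the methyl group is the only enolisable position of 1, and each bromine slows the next enolisation under acid catalysis, so the amount of 2 should set the degree of bromination at two, with residual 3 and any tribromide removed by distillation.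

**Step 2**
Reactants: 4 methyl 3,3-dibromo-2-oxopropanoate; 5 hexanoyl chloride
Product: 7 methyl 3,3-dibromo-2-(hexanoyloxy)acrylate, via triethylammonium enolate 6 (not isolated)
Conditions: 5 (1.1 equiv), Et3N (1.15 equiv, added last, dropwise), CH2Cl2, −20 → 0 °C
Reagents that add atoms: none
Why: Enol ester formation by O-acylation of an enolate; Et3N removes the only C–H of 4 (acidified by the keto ester and two bromines), and the acid chloride takes the oxygen of 6 because the carbon terminus is a crowded CBr2 centre. Adding the amine last keeps free enolate and ketene from 5 at low concentration, and the new double bond has no geometry.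

**Step 3**
Reactants: 7 methyl 3,3-dibromo-2-(hexanoyloxy)acrylate
Product: 10 3-butyl-5-(dibromomethylene)-4-hydroxyfuran-2(5H)-one, via lithium ester enolate 8 (not isolated), via lithium tetronate 9 (not isolated)
Conditions: 7 added slowly to LiN(SiMe3)2 (2.2 equiv), THF (ca. 0.02 M), −78 °C, then −78 → −20 °C; 1 M HCl
Reagents that add atoms: none
Why: LiN(SiMe3)2 removes an α-proton of the hexanoyl group (the only acidic C–H in 7, since the acrylate half has none) to give ester enolate 8, whose α-carbon adds to the neighbouring methyl ester carbonyl to form C3–C4, and collapse of the tetrahedral intermediate expels methoxide. This is a Dieckmann-type intramolecular Claisen condensation of a 2-acyloxyacrylate, the reaction type that closes 5-ylidene tetronic acids from enol esters of arylpyruvates. The one ring formed is the five-membered lactone, closed 5-exo-trig at the ester carbonyl with the enolate double bond inside the new ring (5-enolendo); the ring-closure rules for enolates rate this mode as the less favourable one, yet it is the normal course of tetronic acid formation from α-acyloxy esters, and the planar O1–C5(=CBr2)–C4 unit already holds the reacting carbons close. No stereocentre is created, since C3 becomes sp2 and the CBr2 terminus has no geometry. The selectivity needed is intramolecular C-acylation over cleavage of the activated enol ester by acyl transfer to a second molecule, by methoxide, or by E1cB loss of the dibromo enolate to give butylketene. It should be secured by slow addition of 7 to excess base at −78 °C under dilution, so that each molecule is enolised at once and meets neither neutral ester nor free methoxide, and by the unimolecular five-membered closure. The product is deprotonated as it forms to the stabilised tetronate 9, which takes it out of all equilibria, and the acid quench liberates 10. With no vinylic hydrogen and a non-nucleophilic amide base, the C=CBr2 unit should remain untouched.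

**Step 4**
Reactants: 10 3-butyl-5-(dibromomethylene)-4-hydroxyfuran-2(5H)-one
Product: 12 4-bromo-3-butyl-5-(dibromomethylene)furan-2(5H)-one, via O-iminium bromide 11 (not isolated)
Conditions: (COBr)2 (1.3 equiv), DMF (0.1 equiv), CH2Cl2, 0 °C → rt
Reagents that add atoms: oxalyl bromide, O=C(Br)C(=O)Br
Why: Deoxybromination of a tetronic acid with a bromo-Vilsmeier reagent, a known route to 4-bromofuran-2(5H)-ones; the bromoiminium salt from oxalyl bromide and DMF activates the C4 enol oxygen as 11, bromide adds at C4 and DMF is expelled (addition–elimination). The conditions are non-basic, so the lactone and the electron-poor C5=CBr2 unit should survive.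

## Compound list

1 | methyl pyruvate (methyl 2-oxopropanoate) | CC(=O)C(=O)OC | starting material
2 | bromine | BrBr | starting material
3 | methyl 3-bromo-2-oxopropanoate | COC(=O)C(=O)CBr | intermediate (not isolated)
4 | methyl 3,3-dibromo-2-oxopropanoate | COC(=O)C(=O)C(Br)Br | intermediate
5 | hexanoyl chloride | CCCCCC(Cl)=O | starting material
6 | triethylammonium enolate of 4 (triethylammonium 1,1-dibromo-3-methoxy-3-oxoprop-1-en-2-olate) | COC(=O)C([O-])=C(Br)Br.CC[NH+](CC)CC | intermediate (not isolated)
7 | methyl 3,3-dibromo-2-(hexanoyloxy)acrylate | CCCCCC(=O)OC(=C(Br)Br)C(=O)OC | intermediate
8 | lithium ester enolate of 7 (enolate geometry undefined) | CCCCC=C(O[Li])OC(=C(Br)Br)C(=O)OC | intermediate (not isolated)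
9 | lithium tetronate (lithium salt of 10) | CCCCC1=C(O[Li])C(=C(Br)Br)OC1=O | intermediate (not isolated)
10 | 3-butyl-5-(dibromomethylene)-4-hydroxyfuran-2(5H)-one | CCCCC1=C(O)C(=C(Br)Br)OC1=O | intermediate
11 | O-iminium bromide of 10 (4-[(dimethyliminio)methoxy] derivative, bromide salt) | CCCCC1=C(OC=[N+](C)C)C(=C(Br)Br)OC1=O.[Br-] | intermediate (not isolated)
12 | 4-bromo-3-butyl-5-(dibromomethylene)furan-2(5H)-one | CCCCC1=C(Br)C(=C(Br)Br)OC1=O | target

## Step count and risk

Total steps: 4. Longest linear sequence: 4 steps (1 → 4 → 7 → 10 → 12).

**Step 3 (key step).** The most likely failure is cleavage of the enol ester in competition with ring closure: acyl transfer, or E1cB fragmentation of 8 into butylketene and the dibromo enolate, which is a good leaving group. The enolendo closure is not fast, which gives these pathways time.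

The fallback sets out from 5 and returns at 12; it closes the ring on a saturated ester and builds the exocyclic unit afterwards.
- 5 would be esterified with racemic methyl lactate (Et3N, cat. DMAP, CH2Cl2) to methyl 2-(hexanoyloxy)propanoate F1, an ordinary α-acyloxy ester with an alkoxide-type leaving group.
- Dieckmann closure (KOtBu, THF) should give 3-butyl-4-hydroxy-5-methylfuran-2(5H)-one F2, and oxalyl bromide with catalytic DMF should give 4-bromo-3-butyl-5-methylfuran-2(5H)-one F3.
- Radical bromination of the allylic, oxygen-bearing C5–H (NBS, cat. AIBN, PhCF3, reflux) would give 4,5-dibromo-3-butyl-5-methylfuran-2(5H)-one F4, and Et3N would remove HBr to give 4-bromo-3-butyl-5-methylenefuran-2(5H)-one F5 (the same structure as A6).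
- Two cycles of bromine addition and dehydrobromination then bring the exocyclic carbon to the required level: Br2 to 4,5-dibromo-5-(bromomethyl)-3-butylfuran-2(5H)-one F6, Et3N to 4-bromo-5-(bromomethylene)-3-butylfuran-2(5H)-one F7 (either geometric isomer serves), Br2 to 4,5-dibromo-3-butyl-5-(dibromomethyl)furan-2(5H)-one F8, and Et3N to 12.

This is much longer, but each reaction is standard and no activated enol ester meets a strong base.

**Step 2.** What may go wrong is loss of 4 before acylation: halophilic or nucleophilic attack of the amine on the α,α-dibromoketone, self-condensation of 6, or consumption of 5 as its ketene. C-acylation is the less likely problem.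

The fallback sets out from 4 and returns at 7; it generates the enolate reductively instead of by deprotonation. 4 would be brominated once more (Br2, cat. H2SO4, heat) to methyl 3,3,3-tribromo-2-oxopropanoate F9, which has no acidic hydrogen. Zn dust in Et2O at 0 °C removes one bromine in a Reformatsky-type insertion and gives the bromozinc enolate of methyl 3,3-dibromo-2-oxopropanoate F10 regiospecifically, without amine. O-acylation by 5 in the same flask should give 7.

**Step 1.** The process at risk is control of the degree of bromination. Under- and over-bromination give mono- and tribromides that are difficult to separate cleanly, and the HBr formed can cleave the methyl ester on prolonged heating.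

The fallback sets out from 1 and returns at 4; it introduces each bromine through an isolated silyl enol ether. 1 would be silylated (Me3SiCl, Et3N) to methyl 2-(trimethylsilyloxy)acrylate F11 and brominated with NBS to 3, which is isolated in this variant. A second silylation would give methyl 3-bromo-2-(trimethylsilyloxy)acrylate F12, and NBS would give 4. Each bromination is then stoichiometric on a discrete enol derivative.

**Step 4.** Possible problems are activation at the lactone carbonyl oxygen instead of the C4 hydroxyl, conjugate attack of bromide on the dibromomethylene terminus, or acid-induced degradation by the HBr formed.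

The fallback sets out from 10 and returns at 12; it separates activation from substitution. 10 would be converted with (CF3SO2)2O and i-Pr2NEt in CH2Cl2 at −78 °C into 3-butyl-5-(dibromomethylene)-2-oxo-2,5-dihydrofuran-4-yl trifluoromethanesulfonate F13. This isolable vinylogous acyl triflate should exchange with LiBr in acetone by addition–elimination at C4 under neutral conditions to give 12.

## Further compounds

F1 | step 3 | methyl 2-(hexanoyloxy)propanoate (racemic) | CCCCCC(=O)OC(C)C(=O)OC
F2 | step 3 | 3-butyl-4-hydroxy-5-methylfuran-2(5H)-one (racemic) | CCCCC1=C(O)C(C)OC1=O
F3 | step 3 | 4-bromo-3-butyl-5-methylfuran-2(5H)-one (racemic) | CCCCC1=C(Br)C(C)OC1=O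
F4 | step 3 | 4,5-dibromo-3-butyl-5-methylfuran-2(5H)-one (racemic) | CCCCC1=C(Br)C(C)(Br)OC1=O
F5 | step 3 | 4-bromo-3-butyl-5-methylenefuran-2(5H)-one | CCCCC1=C(Br)C(=C)OC1=O
F6 | step 3 | 4,5-dibromo-5-(bromomethyl)-3-butylfuran-2(5H)-one (racemic) | CCCCC1=C(Br)C(Br)(CBr)OC1=O
F7 | step 3 | 4-bromo-5-(bromomethylene)-3-butylfuran-2(5H)-one (geometry not defined) | CCCCC1=C(Br)C(=CBr)OC1=O
F8 | step 3 | 4,5-dibromo-3-butyl-5-(dibromomethyl)furan-2(5H)-one (racemic) | CCCCC1=C(Br)C(Br)(C(Br)Br)OC1=O
F9 | step 2 | methyl 3,3,3-tribromo-2-oxopropanoate | COC(=O)C(=O)C(Br)(Br)Br
F10 | step 2 | bromozinc enolate of methyl 3,3-dibromo-2-oxopropanoate | COC(=O)C(O[Zn]Br)=C(Br)Br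
F11 | step 1 | methyl 2-(trimethylsilyloxy)acrylate | C=C(O[Si](C)(C)C)C(=O)OC
F12 | step 1 | methyl 3-bromo-2-(trimethylsilyloxy)acrylate (geometry not defined) | COC(=O)C(O[Si](C)(C)C)=CBr
F13 | step 4 | 3-butyl-5-(dibromomethylene)-2-oxo-2,5-dihydrofuran-4-yl trifluoromethanesulfonate | CCCCC1=C(OS(=O)(=O)C(F)(F)F)C(=C(Br)Br)OC1=O
A1 | alternative 1 | methyl 3,3-dibromo-2-butylacrylate | CCCCC(=C(Br)Br)C(=O)OC
A2 | alternative 1 | methyl (E)-3-bromo-2-butyl-3-(chloromagnesio)acrylate | CCCC/C(C(=O)OC)=C(\Br)[Mg]Cl
A3 | alternative 1 | tribromoacetaldehyde | O=CC(Br)(Br)Br
A4 | alternative 1 | 4-bromo-3-butyl-5-(tribromomethyl)furan-2(5H)-one (racemic) | CCCCC1=C(Br)C(C(Br)(Br)Br)OC1=O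
A5 | alternative 2 | (E)-3,4-dibromooct-3-en-2-one | CCCC/C(Br)=C(Br)/C(C)=O
A6 | alternative 2 | 4-bromo-3-butyl-5-methylenefuran-2(5H)-one | CCCCC1=C(Br)C(=C)OC1=O
A7 | alternative 3 | 2-butyl-4-(dibromomethyl)-4-hydroxy-3-isopropoxycyclobut-2-en-1-one (racemic) | CCCCC1=C(OC(C)C)C(O)(C(Br)Br)C1=O
A8 | alternative 3 | 3-butyl-5-(dibromomethylene)-4-isopropoxyfuran-2(5H)-one | CCCCC1=C(OC(C)C)C(=C(Br)Br)OC1=O
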